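Ring numbering used throughout: C1 (C=O), C2 (OH), C3 (heptadecyl), C4 (C=O), C5 (OMe), C6 (H).
Enabling feature: ring atoms C4, C5(OMe), C6(H) and C1(O) carry oxygen in the 1,1,3-pattern of a vinylketene acetal. The remaining pair C2–C3, with the chain on C3, is a disubstituted acetylene once C2–OH is read as a former acetyl group.
Retrosynthetic cuts: C4–O (acetoxylation of an o-quinone), then C2–O (aryl migration from an acetyl group), then ring bonds C3–C4 and C1–C2 together ([4+2]), and last the bond between the alkyne carbon and the first CH2 of the chain.
Forward order: the C17 chain is joined to but-3-yn-2-ol, oxidation gives the ynone, the single ring closes in one cycloaddition–aromatisation, and four further steps raise the arene to the hydroxyquinone.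
The C1 and C5 oxygens leave the cycloaddition already distinguished as free phenol and methyl ether, so no selective methylation is needed.
Stereochemistry: the target has no stereocentre and no stereogenic double bond; the transient centres on the way are racemic and are erased.

Key step: step 4

Assumption: the silyl ketene acetal diene is drawn as its (1Z) isomer, the one expected from deprotonation through the lithium-chelated s-cis enoate; either isomer would lead to the same arene.

Step 1
Reactants: 1 but-3-yn-2-ol (racemic); 2 1-bromoheptadecane
Product: 4 henicos-3-yn-2-ol (racemic), via dilithiated butynol 3 (not isolated)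
Conditions: n-BuLi (2.1 equiv), THF, −78 to 0 °C; DMPU, then 2, 0 °C to rt; H2O
Reagents that add atoms: none
Why: Double deprotonation gives the alkoxide–acetylide 3, whose much more nucleophilic carbon centre alone displaces bromide from the unhindered primary halide (SN2 acetylide alkylation, with DMPU loosening the lithium aggregates); the carbinol centre stays racemic and is removed in step 2.

Step 2
Reactants: 4 henicos-3-yn-2-ol (racemic)
Product: 5 henicos-3-yn-2-one
Conditions: activated MnO2 (15 equiv), CH2Cl2, rt
Reagents that add atoms: none
Why: Activated MnO2 oxidises propargylic alcohols selectively under neutral heterogeneous conditions, so the conjugated ynone should form without isomerisation to an allene and without conjugate addition.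

Step 3
Reactants: 6 methyl (E)-3-methoxybut-2-enoate
Product: 8 (1Z)-1,3-dimethoxy-1-(trimethylsilyloxy)buta-1,3-diene, via lithium dienolate 7 (not isolated)
Conditions: LiN(i-Pr)2 (1.1 equiv), THF, −78 °C; Me3SiCl (1.2 equiv), −78 °C to rt; pentane, filtration, distillation under reduced pressure
Reagents that add atoms: chlorotrimethylsilane, C[Si](C)(C)Cl
Why: Kinetic γ-deprotonation of the methyl group cis to the ester, followed by O-silylation of the extended enolate by the hard silyl chloride, is the standard silyl ketene acetal formation, and the non-aqueous work-up preserves the hydrolysis-sensitive diene.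

Step 4
Reactants: 8 (1Z)-1,3-dimethoxy-1-(trimethylsilyloxy)buta-1,3-diene; 5 henicos-3-yn-2-one
Product: 10 1-(2-heptadecyl-6-hydroxy-4-methoxyphenyl)ethan-1-one, via cyclohexa-1,4-diene cycloadduct 9 (not isolated)
Conditions: 8 (2.5 equiv), toluene, 110 °C, sealed tube, Ar; then 1 M HCl, THF, rt
Reagents that add atoms: none
Why: The three oxygen donors raise the HOMO of 8 and place its largest coefficient on the terminal CH2, which therefore leads the bonding to the electrophilic, chain-bearing alkyne carbon of 5 (C4–C3), the ketene acetal carbon following onto the carbon next to the acetyl group (C1–C2) within one concerted but markedly asynchronous normal-electron-demand Diels–Alder reaction. The closest known reaction type is the thermal benzannulation of vinylketene silyl acetals (1-alkoxy-1-silyloxy-3-alkoxybutadienes) by conjugated alkynones and alkynoates, a standard entry to mono-O-methylated resorcinols. The single ring is closed in an intermolecular [4+2] mode, four diene carbons plus two alkyne carbons giving the six-membered carbocycle of cyclohexa-1,4-diene 9. Dilute acid then collapses the mixed methyl silyl ketal at C1 to a carbonyl group with loss of methanol and the silyl group, and the dienone enolises through its C4 methylene to the arene, whose phenol is held by a hydrogen bond to the acetyl oxygen. No lasting stereocentre is created, since the ketal carbon of 9 forms as a racemate and becomes planar on aromatisation, which also erases the diene geometry. The step needs one regiochemical sense and attack on C≡C instead of C=O: the complementary polarity of the two partners secures the former, and working without any Lewis acid, under which a ketone carbonyl is a poor heterodienophile, secures the latter.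

Step 5
Reactants: 10 1-(2-heptadecyl-6-hydroxy-4-methoxyphenyl)ethan-1-one
Product: 12 3-heptadecyl-5-methoxybenzene-1,2-diol, via aryl acetate 11 (not isolated)
Conditions: 30% aq. H2O2 (1.2 equiv), NaOH (3 equiv), THF–MeOH–H2O, 0 °C to rt, Ar; then 1 M HCl
Reagents that add atoms: hydrogen peroxide, OO
Why: In the Dakin oxidation hydroperoxide adds to the acetyl carbonyl, which its two ortho neighbours twist out of conjugation, and the very electron-rich aryl group (ortho phenoxide, para methoxy) migrates to oxygen to give acetate 11, which hydroxide cleaves at once, while argon and a near-stoichiometric charge of peroxide protect the catechol.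

Step 6
Reactants: 12 3-heptadecyl-5-methoxybenzene-1,2-diol
Product: 13 3-heptadecyl-5-methoxycyclohexa-3,5-diene-1,2-dione
Conditions: Ag2O (2.5 equiv), Na2SO4, Et2O, rt, dark; filtration, used without delay
Reagents that add atoms: none
Why: Ag2O in dry ether is the classical neutral two-electron oxidant for catechols, and the o-quinone should be manageable because the C5 methoxy group stabilises it as a vinylogous ester and the C3 chain hinders dimerisation.

Step 7
Reactants: 13 3-heptadecyl-5-methoxycyclohexa-3,5-diene-1,2-dione
Product: 14 3-heptadecyl-5-methoxybenzene-1,2,4-triyl triacetate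
Conditions: Ac2O, conc. H2SO4 (cat.), 0 °C to rt; then ice–water
Reagents that add atoms: acetic anhydride, CC(=O)OC(C)=O
Why: In the Thiele–Winter acetoxylation the acid-activated quinone should take up acetate at C4, the unsubstituted β-carbon of the C2 enone, because the C1 carbonyl is tied up as a vinylogous ester of the C5 methoxy group and attack at C4 leaves that conjugation intact, after which enolisation and full acetylation trap the 1,2,4-trioxygenated arene.

Step 8
Reactants: 14 3-heptadecyl-5-methoxybenzene-1,2,4-triyl triacetate
Product: 16 3-heptadecyl-2-hydroxy-5-methoxycyclohexa-2,5-diene-1,4-dione (irisoquin B), via benzenetriol 15 (not isolated)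
Conditions: K2CO3 (4 equiv), MeOH–THF, air, rt; then 1 M HCl
Reagents that add atoms: none
Why: Base-mediated transesterification frees triol 15, whose electron-rich anion is autoxidised by air across C1 and C4 to the 2-hydroxy-1,4-quinone, while methanol as the only nucleophile makes any exchange at the C5 vinylogous ester degenerate and the product rests as its delocalised anion until acidification.

Compound list
1 | but-3-yn-2-ol (racemic) | CC(O)C#C | starting material
2 | 1-bromoheptadecane | CCCCCCCCCCCCCCCCCBr | starting material
3 | dilithium salt of but-3-yn-2-ol (lithium alkoxide and lithium acetylide, racemic) | CC(O[Li])C#C[Li] | intermediate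
4 | henicos-3-yn-2-ol (racemic) | CCCCCCCCCCCCCCCCCC#CC(C)O | intermediate
5 | henicos-3-yn-2-one | CCCCCCCCCCCCCCCCCC#CC(C)=O | intermediate
6 | methyl (E)-3-methoxybut-2-enoate | CO/C(C)=C/C(=O)OC | starting material
7 | lithium (1E)-1,3-dimethoxybuta-1,3-dien-1-olate (OLi cis to C3, same spatial arrangement as in 8) | C=C(OC)/C=C(/OC)O[Li] | intermediate
8 | (1Z)-1,3-dimethoxy-1-(trimethylsilyloxy)buta-1,3-diene | C=C(OC)/C=C(/OC)O[Si](C)(C)C | intermediate
9 | 1-[2-heptadecyl-4,6-dimethoxy-6-(trimethylsilyloxy)cyclohexa-1,4-dien-1-yl]ethan-1-one (racemic at the ketal carbon) | CCCCCCCCCCCCCCCCCC1=C(C(C)=O)C(OC)(O[Si](C)(C)C)C=C(OC)C1 | intermediate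
10 | 1-(2-heptadecyl-6-hydroxy-4-methoxyphenyl)ethan-1-one | CCCCCCCCCCCCCCCCCc1cc(OC)cc(O)c1C(C)=O | intermediate
11 | 2-heptadecyl-6-hydroxy-4-methoxyphenyl acetate | CCCCCCCCCCCCCCCCCc1cc(OC)cc(O)c1OC(C)=O | intermediate
12 | 3-heptadecyl-5-methoxybenzene-1,2-diol | CCCCCCCCCCCCCCCCCc1cc(OC)cc(O)c1O | intermediate
13 | 3-heptadecyl-5-methoxycyclohexa-3,5-diene-1,2-dione | CCCCCCCCCCCCCCCCCC1=CC(OC)=CC(=O)C1=O | intermediate
14 | 3-heptadecyl-5-methoxybenzene-1,2,4-triyl triacetate | CCCCCCCCCCCCCCCCCc1c(OC(C)=O)c(OC(C)=O)cc(OC)c1OC(C)=O | intermediate
15 | 3-heptadecyl-5-methoxybenzene-1,2,4-triol | CCCCCCCCCCCCCCCCCc1c(O)c(O)cc(OC)c1O | intermediate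
16 | 3-heptadecyl-2-hydroxy-5-methoxycyclohexa-2,5-diene-1,4-dione (irisoquin B) | CCCCCCCCCCCCCCCCCC1=C(O)C(=O)C=C(OC)C1=O | target

Total step count: 8.
Longest linear sequence: 7 steps (1, 2, 4, 5, 6, 7, 8); step 3 is the convergent branch.

Steps most likely to fail

**Step 7.** Acetate may add at the methoxy-bearing C5 with loss of the methyl ether, or at C6 instead of the crowded C4. The acid may also tautomerise the quinone toward its side chain.
- The fallback sets out from 10 and comes back at 15. It brings in the C4 oxygen before the acetyl group is exchanged, so no o-quinone is needed.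
- Elbs persulfate oxidation of the phenolate of 10 (K2S2O8, aq. NaOH–pyridine, rt) attacks the free position para to the phenol oxygen. It should give potassium 3-acetyl-2-heptadecyl-4-hydroxy-6-methoxyphenyl sulfate F1.
- Warm dilute HCl hydrolyses this to 1-(2-heptadecyl-3,6-dihydroxy-4-methoxyphenyl)ethan-1-one F2.
- Dakin oxidation of the latter (H2O2, NaOH, THF–H2O, Ar) passes through 2-heptadecyl-3,6-dihydroxy-4-methoxyphenyl acetate F3 and delivers triol 15.
- Triol 15 is aerated as in step 8 to give 16, and steps 5 to 7 are bypassed.

**Step 4.** The β-alkyl-substituted ynone may react so slowly that other processes overtake ring closure. These are thermal decay or adventitious hydrolysis of the diene, and a Mukaiyama-type addition to the ketone carbonyl.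
- The fallback sets out from 2 and comes back at 10. It functionalises a purchased arene instead of building the ring.
- Bromide 2 and magnesium in THF give heptadecylmagnesium bromide F4.
- Kumada coupling with 1-bromo-3,5-dimethoxybenzene under NiCl2(dppp) catalysis gives 1-heptadecyl-3,5-dimethoxybenzene F5.
- Friedel–Crafts acetylation (AcCl, SnCl4, CH2Cl2, 0 °C) goes to the position ortho to the chain and para to a methoxy group, as is usual for 5-alkylresorcinol dimethyl ethers. This gives 1-(2-heptadecyl-4,6-dimethoxyphenyl)ethan-1-one F6.
- BCl3 (CH2Cl2, −78 to 0 °C), chelated by the ketone, cleaves only the ortho methyl ether to give 10.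

**Step 5.** Hydroperoxide may add only sluggishly to the flanked, phenoxide-deactivated ketone, and the catechol may be over-oxidised in alkaline peroxide.
- The fallback sets out from 10 and comes back at 12. It replaces the basic Dakin manifold by an acid-promoted Baeyer–Villiger oxidation of a masked phenol.
- Acetylation (Ac2O, pyridine, DMAP) gives 2-acetyl-3-heptadecyl-5-methoxyphenyl acetate F7.
- m-CPBA with catalytic CF3CO2H in CH2Cl2 induces aryl migration to 3-heptadecyl-5-methoxy-1,2-phenylene diacetate F8, in which the catechol never meets the oxidant unprotected.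
- K2CO3 in degassed MeOH under argon then releases 12.

Further compounds
F1 | step 7 | potassium 3-acetyl-2-heptadecyl-4-hydroxy-6-methoxyphenyl sulfate | CCCCCCCCCCCCCCCCCc1c(OS(=O)(=O)[O-])c(OC)cc(O)c1C(C)=O.[K+]
F2 | step 7 | 1-(2-heptadecyl-3,6-dihydroxy-4-methoxyphenyl)ethan-1-one | CCCCCCCCCCCCCCCCCc1c(O)c(OC)cc(O)c1C(C)=O
F3 | step 7 | 2-heptadecyl-3,6-dihydroxy-4-methoxyphenyl acetate | CCCCCCCCCCCCCCCCCc1c(O)c(OC)cc(O)c1OC(C)=O
F4 | step 4 | heptadecylmagnesium bromide | CCCCCCCCCCCCCCCCC[Mg]Br
F5 | step 4 | 1-heptadecyl-3,5-dimethoxybenzene | CCCCCCCCCCCCCCCCCc1cc(OC)cc(OC)c1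
F6 | step 4 | 1-(2-heptadecyl-4,6-dimethoxyphenyl)ethan-1-one | CCCCCCCCCCCCCCCCCc1cc(OC)cc(OC)c1C(C)=O
F7 | step 5 | 2-acetyl-3-heptadecyl-5-methoxyphenyl acetate | CCCCCCCCCCCCCCCCCc1cc(OC)cc(OC(C)=O)c1C(C)=O
F8 | step 5 | 3-heptadecyl-5-methoxy-1,2-phenylene diacetate | CCCCCCCCCCCCCCCCCc1cc(OC)cc(OC(C)=O)c1OC(C)=O
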